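**Plan**

1. Ring numbering used here: O1, C2 (quaternary, Me and side chain), C3 (OAc), C4, C5, C6 (exocyclic E-alkene), C7. The acetates and the C3 carbinol go back to a 2,2-disubstituted oxepan-3-one, which is cut at C3–C4 and at O1–C2.
2. Enabling feature: O1–C2–C3 is an α-alkoxy carbinol, that is a reduced α-alkoxy ketone. C3 (a carbonyl carbon, normally an acceptor) is made a donor and C2 an acceptor by holding both in one 2-sulfonyl-3-methyloxirane, while O1 and C4 are the two ends of a five-atom hydroxy triflate (O1, C7, C6, C5, C4).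
3. Forward order: side chain first (C4'/C5' pair, three-carbon extension to an alkyne, vinyl sulfoxide, epoxy sulfone); separately the O1/C4–C7 unit with its E-alkene from but-2-yne-1,4-diol; then union and oxepane closure in one flask; ketone reduction, acetylation, desilylation.
4. Stereochemistry: C4'/C5' from a Brown (Z)-crotylboration; C2 from a sulfoxide-directed nucleophilic epoxidation followed by inversion in the ring closure; C3 from a Corey–Bakshi–Shibata reduction; alkene geometry from an anti carbomagnesiation.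

Key step: step 15

Assumption: in step 10 the peroxide is taken to add to the alkene face on the side of the sulfinyl oxygen (anti to the tolyl group) of the (S)-sulfoxide; if the facial sense were the reverse, the enantiomeric sulfinate ester would be used in step 8.

Abbreviations: TBDPS = tert-butyldiphenylsilyl, Tr = triphenylmethyl, Tol = 4-methylphenyl.

**Step 1**
Reactants: 1 4-methylpent-3-en-1-ol
Product: 2 4-methylpent-3-enal
Conditions: TEMPO (cat.), PhI(OAc)2, CH2Cl2, 0 °C to rt; used at once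
Reagents that add atoms: none
Why: oxoammonium (TEMPO) oxidation of a primary alcohol stops at the aldehyde under near-neutral conditions, so the β,γ-alkene should stay out of conjugation and no stereocentre is formed.

**Step 2**
Reactants: 2 4-methylpent-3-enal
Product: 4 (3R,4R)-3,7-dimethylocta-1,6-dien-4-ol, via borinate ester 3 (not isolated)
Conditions: cis-but-2-ene, KOt-Bu, n-BuLi, THF, −78 to −45 °C; (−)-Ipc2BOMe (from (+)-α-pinene), −78 °C; BF3·OEt2; 2, −78 °C; then NaOH, H2O2, rt
Reagents that add atoms: cis-but-2-ene C/C=C\C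
Why: Brown crotylboration through a closed chair transition state, in which the Z-crotyl geometry gives the syn methyl/hydroxyl pair and the isopinocampheyl groups from (+)-α-pinene direct attack to the Si face of the aldehyde, should set (3R,4R).

**Step 3**
Reactants: 4 (3R,4R)-3,7-dimethylocta-1,6-dien-4-ol
Product: 5 tert-butyl{[(3R,4R)-3,7-dimethylocta-1,6-dien-4-yl]oxy}diphenylsilane
Conditions: TBDPSCl, imidazole, DMAP (cat.), DMF, rt to 40 °C
Reagents that add atoms: tert-butylchlorodiphenylsilane CC(C)(C)[Si](Cl)(c1ccccc1)c1ccccc1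
Why: silylation of a secondary alcohol gives a bulky, acid-stable ether whose oxygen cannot take part in the later epoxide opening and which should survive to the last step.

**Step 4**
Reactants: 5 tert-butyl{[(3R,4R)-3,7-dimethylocta-1,6-dien-4-yl]oxy}diphenylsilane
Product: 7 (3R,4R)-4-(TBDPS-oxy)-3,7-dimethyloct-6-en-1-ol, via B-alkyl-9-BBN 6 (not isolated)
Conditions: 9-BBN-H, THF, 0 °C to rt; then NaOH, H2O2, 0 °C
Reagents that add atoms: hydrogen peroxide OO
Why: hydroboration–oxidation with 9-BBN-H is selective for the monosubstituted alkene over the trisubstituted one and places oxygen on the terminal carbon without touching a stereocentre.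

**Step 5**
Reactants: 7 (3R,4R)-4-(TBDPS-oxy)-3,7-dimethyloct-6-en-1-ol
Product: 8 tert-butyl{[(3R,4R)-1-iodo-3,7-dimethyloct-6-en-4-yl]oxy}diphenylsilane
Conditions: I2, PPh3, imidazole, CH2Cl2, 0 °C to rt
Reagents that add atoms: iodine II
Why: Appel-type iodination of a primary alcohol by SN2 displacement of the alkoxyphosphonium ion.

**Step 6**
Reactants: 8 tert-butyl{[(3R,4R)-1-iodo-3,7-dimethyloct-6-en-4-yl]oxy}diphenylsilane
Product: 9 (6R,7R)-7-(TBDPS-oxy)-6,10-dimethyl-1-(trimethylsilyl)undec-9-en-1-yne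
Conditions: 1-(trimethylsilyl)propyne, n-BuLi, THF, −78 °C; then 8, DMPU, −78 °C to rt
Reagents that add atoms: 1-(trimethylsilyl)propyne CC#C[Si](C)(C)C
Why: alkylation of propargylic lithiated 1-(trimethylsilyl)propyne by a primary iodide adds three carbons, the silyl group steering the reaction to the propargylic carbon.

**Step 7**
Reactants: 9 (6R,7R)-7-(TBDPS-oxy)-6,10-dimethyl-1-(trimethylsilyl)undec-9-en-1-yne
Product: 10 (6R,7R)-7-(TBDPS-oxy)-6,10-dimethylundec-9-en-1-yne
Conditions: K2CO3 (cat.), MeOH, rt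
Reagents that add atoms: none
Why: base-catalysed methanolysis of the alkynyl C–Si bond, which leaves the hindered silyl ether alone.

**Step 8**
Reactants: 10 (6R,7R)-7-(TBDPS-oxy)-6,10-dimethylundec-9-en-1-yne
Product: 12 1-methyl-4-{(R)-[(6R,7R)-7-(TBDPS-oxy)-6,10-dimethylundec-9-en-1-yn-1-yl]sulfinyl}benzene, via alkynylmagnesium bromide 11 (not isolated)
Conditions: EtMgBr, THF, 0 to 40 °C; then (1S,2R,5S)-(+)-menthyl (R)-p-toluenesulfinate, toluene, −20 °C
Reagents that add atoms: (1S,2R,5S)-menthyl (R)-4-methylbenzenesulfinate CC(C)[C@H]1CC[C@H](C)C[C@@H]1O[S@@](=O)c1ccc(C)cc1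
Why: Andersen sulfoxide synthesis, in which the alkynyl Grignard reagent displaces menthoxide at sulfur with inversion, so the sulfur configuration is set by the sulfinate ester.

**Step 9**
Reactants: 12 1-methyl-4-{(R)-[(6R,7R)-7-(TBDPS-oxy)-6,10-dimethylundec-9-en-1-yn-1-yl]sulfinyl}benzene
Product: 14 1-methyl-4-{(S)-[(1Z,6R,7R)-7-(TBDPS-oxy)-2,6,10-trimethylundeca-1,9-dien-1-yl]sulfinyl}benzene, via alkenylcopper 13 (not isolated)
Conditions: MeMgBr, CuBr·SMe2, THF, −78 °C; then 12, −78 °C; aq NH4Cl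
Reagents that add atoms: methylmagnesium bromide C[Mg]Br
Why: syn carbocupration of the alkynyl sulfoxide puts methyl on the β-carbon cis to copper, and protonation with retention should give the Z alkene (sulfur cis to the long chain) with sulfur untouched, the descriptor changing from R to S only through the CIP ranking.

**Step 10**
Reactants: 14 1-methyl-4-{(S)-[(1Z,6R,7R)-7-(TBDPS-oxy)-2,6,10-trimethylundeca-1,9-dien-1-yl]sulfinyl}benzene
Product: 16 (2S,3R)-3-methyl-2-[(4-methylphenyl)sulfonyl]-3-[(4R,5R)-5-(TBDPS-oxy)-4,8-dimethylnon-7-en-1-yl]oxirane, via sulfinyl oxirane 15 (not isolated)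
Conditions: t-BuOOH (excess), KOt-Bu, THF, −20 to 0 °C
Reagents that add atoms: tert-butyl hydroperoxide CC(C)(C)OO
Why: sulfoxide-directed Weitz–Scheffer nucleophilic epoxidation should add peroxide to the β-carbon from the face set by the sulfinyl group (assumption above) and so fix the (3R) oxirane carbon, after which excess peroxide oxidises the sulfinyl sulfur to the sulfone while the electron-rich prenyl alkene is inert to the nucleophilic oxidant.

**Step 11**
Reactants: 17 but-2-yne-1,4-diol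
Product: 19 (2E)-2-ethenylbut-2-ene-1,4-diol, via alkenylmagnesium alkoxide 18 (not isolated)
Conditions: vinylMgCl (excess), THF–toluene, reflux; aq NH4Cl
Reagents that add atoms: vinylmagnesium chloride C=C[Mg]Cl
Why: alkoxide-directed anti carbomagnesiation of a propargylic alcohol puts vinyl on one alkyne carbon and magnesium anti to it in a five-membered chelate, so protonation should give the E alkene with the two CH2OH groups trans.

**Step 12**
Reactants: 19 (2E)-2-ethenylbut-2-ene-1,4-diol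
Product: 20 (2E)-2-ethenyl-1,4-bis(trityloxy)but-2-ene
Conditions: TrCl, Et3N, DMAP (cat.), CH2Cl2, rt
Reagents that add atoms: trityl chloride ClC(c1ccccc1)(c1ccccc1)c1ccccc1
Why: tritylation of both primary alcohols gives very bulky ethers whose oxygens should not displace the later triflate and which fall off under the acid of step 15.

**Step 13**
Reactants: 20 (2E)-2-ethenyl-1,4-bis(trityloxy)but-2-ene
Product: 22 (3E)-5-(trityloxy)-3-[(trityloxy)methyl]pent-3-en-1-ol, via B-alkyl-9-BBN 21 (not isolated)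
Conditions: 9-BBN-H, THF, 0 °C to rt; then NaOH, H2O2, 0 °C
Reagents that add atoms: hydrogen peroxide OO
Why: 9-BBN-H attacks only the terminal vinyl carbon of the diene and not the hindered trisubstituted alkene, so oxidation should give the homoallylic primary alcohol with the alkene geometry intact.

**Step 14**
Reactants: 22 (3E)-5-(trityloxy)-3-[(trityloxy)methyl]pent-3-en-1-ol
Product: 23 (3E)-5-(trityloxy)-3-[(trityloxy)methyl]pent-3-en-1-yl trifluoromethanesulfonate
Conditions: Tf2O, 2,6-lutidine, CH2Cl2, −78 °C; cold filtration, used at once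
Reagents that add atoms: trifluoromethanesulfonic anhydride O=S(=O)(OS(=O)(=O)C(F)(F)F)C(F)(F)F
Why: sulfonylation of a primary alcohol with Tf2O and a hindered pyridine base at low temperature.

**Step 15**
Reactants: 16 (2S,3R)-3-methyl-2-[(4-methylphenyl)sulfonyl]-3-[(4R,5R)-5-(TBDPS-oxy)-4,8-dimethylnon-7-en-1-yl]oxirane; 23 (3E)-5-(trityloxy)-3-[(trityloxy)methyl]pent-3-en-1-yl trifluoromethanesulfonate
Product: 27 (2S,6E)-2-[(4R,5R)-5-(TBDPS-oxy)-4,8-dimethylnon-7-en-1-yl]-6-(2-hydroxyethylidene)-2-methyloxepan-3-one, via oxiranyllithium 24 (not isolated), via alkylated epoxy sulfone 25 (not isolated), via dihydroxy epoxy sulfone 26 (not isolated)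
Conditions: n-BuLi added to 16 + 23, THF–DMPU, −100 °C; then TsOH·H2O (excess), wet CHCl3, −100 °C to rt, same flask
Reagents that add atoms: none
Why: n-BuLi deprotonates the sulfonyl-bearing oxirane carbon of 16 in the presence of 23, and the sulfonyl-stabilised oxiranyllithium, an acyl-anion equivalent, is alkylated at once by the primary triflate to form the C3–C4 bond; TsOH·H2O then removes both trityl groups, the freed allylic hydroxyl opens the protonated epoxide at its tertiary carbon to form the O1–C2 bond, and the resulting α-sulfonyl alkoxide expels p-toluenesulfinate to leave the C3 ketone. The closest known reaction type is the alkylation of sulfonyl-stabilised oxiranyllithiums with primary triflates followed by acid-induced endo cyclisation of the hydroxy epoxy sulfone to a cyclic ether ketone, here run without isolating the coupling product. The oxepane closes by a 7-endo-tet opening of the epoxide. The quaternary C2 arises by stereospecific SN2-type inversion of the (3R) oxirane carbon, so it is controlled by step 10, and the sulfonyl carbon ends as the carbonyl, so its configuration is without consequence. Endo opening is needed over 6-exo opening and should be secured by the sulfonyl group, which deactivates and blocks its own carbon, and by the cation-stabilising methyl-bearing carbon; the second hydroxyl could only close an eight-membered ring. The coupling must also outrun internal displacement of the triflate, which the bulk of the trityl ethers and the −100 °C in-situ protocol are meant to ensure.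

**Step 16**
Reactants: 27 (2S,6E)-2-[(4R,5R)-5-(TBDPS-oxy)-4,8-dimethylnon-7-en-1-yl]-6-(2-hydroxyethylidene)-2-methyloxepan-3-one
Product: 28 (2S,3R,6E)-2-[(4R,5R)-5-(TBDPS-oxy)-4,8-dimethylnon-7-en-1-yl]-6-(2-hydroxyethylidene)-2-methyloxepan-3-ol
Conditions: (S)-2-methyl-CBS-oxazaborolidine, catecholborane, toluene, −78 to −40 °C
Reagents that add atoms: none
Why: Corey–Bakshi–Shibata reduction of a ketone flanked by a quaternary carbon (large) and a methylene (small) should deliver hydride under reagent control to give the (3R) alcohol, and catecholborane does not hydroborate the alkenes at this temperature.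

**Step 17**
Reactants: 28 (2S,3R,6E)-2-[(4R,5R)-5-(TBDPS-oxy)-4,8-dimethylnon-7-en-1-yl]-6-(2-hydroxyethylidene)-2-methyloxepan-3-ol
Product: 29 (2S,3R,6E)-6-(2-acetoxyethylidene)-2-[(4R,5R)-5-(TBDPS-oxy)-4,8-dimethylnon-7-en-1-yl]-2-methyloxepan-3-yl acetate
Conditions: Ac2O, pyridine, DMAP (cat.), CH2Cl2, rt
Reagents that add atoms: acetic anhydride CC(=O)OC(C)=O
Why: DMAP-catalysed acylation should esterify both the primary allylic and the hindered secondary hydroxyl while the side-chain oxygen stays silylated.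

**Step 18**
Reactants: 29 (2S,3R,6E)-6-(2-acetoxyethylidene)-2-[(4R,5R)-5-(TBDPS-oxy)-4,8-dimethylnon-7-en-1-yl]-2-methyloxepan-3-yl acetate
Product: 30 (2S,3R,6E)-6-(2-acetoxyethylidene)-2-[(4R,5R)-5-hydroxy-4,8-dimethylnon-7-en-1-yl]-2-methyloxepan-3-yl acetate
Conditions: TBAF, AcOH, THF, rt to 45 °C
Reagents that add atoms: none
Why: fluoride-induced Si–O cleavage, buffered with acetic acid so that the two acetates should neither migrate nor hydrolyse.

**Compound list**

1 | 4-methylpent-3-en-1-ol | CC(C)=CCCO | starting material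
2 | 4-methylpent-3-enal | CC(C)=CCC=O | intermediate
3 | (3R,4R)-3,7-dimethylocta-1,6-dien-4-yl diisopinocampheylborinate | C=C[C@@H](C)[C@H](OB([C@@H]1C[C@@H]2C[C@H]([C@H]1C)C2(C)C)[C@@H]1C[C@@H]2C[C@H]([C@H]1C)C2(C)C)CC=C(C)C | intermediate (not isolated)
4 | (3R,4R)-3,7-dimethylocta-1,6-dien-4-ol | C=C[C@@H](C)[C@H](O)CC=C(C)C | intermediate
5 | tert-butyl{[(3R,4R)-3,7-dimethylocta-1,6-dien-4-yl]oxy}diphenylsilane | C=C[C@@H](C)[C@H](O[Si](c1ccccc1)(c1ccccc1)C(C)(C)C)CC=C(C)C | intermediate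
6 | 9-[(3R,4R)-4-(TBDPS-oxy)-3,7-dimethyloct-6-en-1-yl]-9-borabicyclo[3.3.1]nonane | C1CCC2CCCC1B2CC[C@@H](C)[C@H](O[Si](c1ccccc1)(c1ccccc1)C(C)(C)C)CC=C(C)C | intermediate (not isolated)
7 | (3R,4R)-4-(TBDPS-oxy)-3,7-dimethyloct-6-en-1-ol | OCC[C@@H](C)[C@H](O[Si](c1ccccc1)(c1ccccc1)C(C)(C)C)CC=C(C)C | intermediate
8 | tert-butyl{[(3R,4R)-1-iodo-3,7-dimethyloct-6-en-4-yl]oxy}diphenylsilane | ICC[C@@H](C)[C@H](O[Si](c1ccccc1)(c1ccccc1)C(C)(C)C)CC=C(C)C | intermediate
9 | (6R,7R)-7-(TBDPS-oxy)-6,10-dimethyl-1-(trimethylsilyl)undec-9-en-1-yne | C[Si](C)(C)C#CCCC[C@@H](C)[C@H](O[Si](c1ccccc1)(c1ccccc1)C(C)(C)C)CC=C(C)C | intermediate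
10 | (6R,7R)-7-(TBDPS-oxy)-6,10-dimethylundec-9-en-1-yne | C#CCCC[C@@H](C)[C@H](O[Si](c1ccccc1)(c1ccccc1)C(C)(C)C)CC=C(C)C | intermediate
11 | bromomagnesium acetylide of 10 | Br[Mg]C#CCCC[C@@H](C)[C@H](O[Si](c1ccccc1)(c1ccccc1)C(C)(C)C)CC=C(C)C | intermediate (not isolated)
12 | 1-methyl-4-{(R)-[(6R,7R)-7-(TBDPS-oxy)-6,10-dimethylundec-9-en-1-yn-1-yl]sulfinyl}benzene | Cc1ccc(cc1)[S@@](=O)C#CCCC[C@@H](C)[C@H](O[Si](c1ccccc1)(c1ccccc1)C(C)(C)C)CC=C(C)C | intermediate
13 | 1-cuprio derivative of 14 (copper on the sulfinyl-bearing alkene carbon, cis to the new methyl) | Cc1ccc(cc1)[S@@](=O)/C([Cu])=C(/C)CCC[C@@H](C)[C@H](O[Si](c1ccccc1)(c1ccccc1)C(C)(C)C)CC=C(C)C | intermediate (not isolated)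
14 | 1-methyl-4-{(S)-[(1Z,6R,7R)-7-(TBDPS-oxy)-2,6,10-trimethylundeca-1,9-dien-1-yl]sulfinyl}benzene | Cc1ccc(cc1)[S@@](=O)/C=C(/C)CCC[C@@H](C)[C@H](O[Si](c1ccccc1)(c1ccccc1)C(C)(C)C)CC=C(C)C | intermediate
15 | (2S,3R)-3-methyl-2-[(4-methylphenyl)sulfinyl]-3-[(4R,5R)-5-(TBDPS-oxy)-4,8-dimethylnon-7-en-1-yl]oxirane (sulfur as in 14) | Cc1ccc(cc1)[S@@](=O)[C@@H]1O[C@]1(C)CCC[C@@H](C)[C@H](O[Si](c1ccccc1)(c1ccccc1)C(C)(C)C)CC=C(C)C | intermediate (not isolated)
16 | (2S,3R)-3-methyl-2-[(4-methylphenyl)sulfonyl]-3-[(4R,5R)-5-(TBDPS-oxy)-4,8-dimethylnon-7-en-1-yl]oxirane | Cc1ccc(cc1)S(=O)(=O)[C@@H]1O[C@]1(C)CCC[C@@H](C)[C@H](O[Si](c1ccccc1)(c1ccccc1)C(C)(C)C)CC=C(C)C | intermediate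
17 | but-2-yne-1,4-diol | OCC#CCO | starting material
18 | chloromagnesium alkenyl bis(alkoxide) from anti addition of vinyl and magnesium to 17 | C=C/C(CO[Mg]Cl)=C(/[Mg]Cl)CO[Mg]Cl | intermediate (not isolated)
19 | (2E)-2-ethenylbut-2-ene-1,4-diol | OC/C=C(/CO)C=C | intermediate
20 | (2E)-2-ethenyl-1,4-bis(trityloxy)but-2-ene | C=C/C(COC(c1ccccc1)(c1ccccc1)c1ccccc1)=C\COC(c1ccccc1)(c1ccccc1)c1ccccc1 | intermediate
21 | 9-{(3E)-5-(trityloxy)-3-[(trityloxy)methyl]pent-3-en-1-yl}-9-borabicyclo[3.3.1]nonane | C1CCC2CCCC1B2CC/C(COC(c1ccccc1)(c1ccccc1)c1ccccc1)=C\COC(c1ccccc1)(c1ccccc1)c1ccccc1 | intermediate (not isolated)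
22 | (3E)-5-(trityloxy)-3-[(trityloxy)methyl]pent-3-en-1-ol | OCC/C(COC(c1ccccc1)(c1ccccc1)c1ccccc1)=C\COC(c1ccccc1)(c1ccccc1)c1ccccc1 | intermediate
23 | (3E)-5-(trityloxy)-3-[(trityloxy)methyl]pent-3-en-1-yl trifluoromethanesulfonate | FC(F)(F)S(=O)(=O)OCC/C(COC(c1ccccc1)(c1ccccc1)c1ccccc1)=C\COC(c1ccccc1)(c1ccccc1)c1ccccc1 | intermediate
24 | 2-lithio derivative of 16 (lithium on the sulfonyl-bearing oxirane carbon) | Cc1ccc(cc1)S(=O)(=O)[C@]1([Li])O[C@]1(C)CCC[C@@H](C)[C@H](O[Si](c1ccccc1)(c1ccccc1)C(C)(C)C)CC=C(C)C | intermediate (not isolated)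
25 | oxirane 16 carrying the (3E)-5-(trityloxy)-3-[(trityloxy)methyl]pent-3-en-1-yl group on its sulfonyl-bearing carbon | Cc1ccc(cc1)S(=O)(=O)[C@]1(CC/C(COC(c2ccccc2)(c2ccccc2)c2ccccc2)=C\COC(c2ccccc2)(c2ccccc2)c2ccccc2)O[C@]1(C)CCC[C@@H](C)[C@H](O[Si](c2ccccc2)(c2ccccc2)C(C)(C)C)CC=C(C)C | intermediate (not isolated)
26 | bis-detritylated 25 (two free primary allylic hydroxyls) | Cc1ccc(cc1)S(=O)(=O)[C@]1(CC/C(CO)=C\CO)O[C@]1(C)CCC[C@@H](C)[C@H](O[Si](c2ccccc2)(c2ccccc2)C(C)(C)C)CC=C(C)C | intermediate (not isolated)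
27 | (2S,6E)-2-[(4R,5R)-5-(TBDPS-oxy)-4,8-dimethylnon-7-en-1-yl]-6-(2-hydroxyethylidene)-2-methyloxepan-3-one | OC/C=C1\CCC(=O)[C@](C)(CCC[C@@H](C)[C@H](O[Si](c2ccccc2)(c2ccccc2)C(C)(C)C)CC=C(C)C)OC1 | intermediate
28 | (2S,3R,6E)-2-[(4R,5R)-5-(TBDPS-oxy)-4,8-dimethylnon-7-en-1-yl]-6-(2-hydroxyethylidene)-2-methyloxepan-3-ol | OC/C=C1\CC[C@@H](O)[C@](C)(CCC[C@@H](C)[C@H](O[Si](c2ccccc2)(c2ccccc2)C(C)(C)C)CC=C(C)C)OC1 | intermediate
29 | (2S,3R,6E)-6-(2-acetoxyethylidene)-2-[(4R,5R)-5-(TBDPS-oxy)-4,8-dimethylnon-7-en-1-yl]-2-methyloxepan-3-yl acetate | CC(=O)OC/C=C1\CC[C@@H](OC(C)=O)[C@](C)(CCC[C@@H](C)[C@H](O[Si](c2ccccc2)(c2ccccc2)C(C)(C)C)CC=C(C)C)OC1 | intermediate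
30 | (2S,3R,6E)-6-(2-acetoxyethylidene)-2-[(4R,5R)-5-hydroxy-4,8-dimethylnon-7-en-1-yl]-2-methyloxepan-3-yl acetate | CC(=O)OC/C=C1\CC[C@@H](OC(C)=O)[C@](C)(CCC[C@@H](C)[C@H](O)CC=C(C)C)OC1 | target

**Step count**

Total: 18 steps. Longest linear sequence: 14 steps (steps 1–10, then 15–18).

**Steps most likely to fail**

1. Step 15. The triflate may be lost by internal displacement, or the oxiranyllithium may decompose before the C–C bond forms. The seven-membered endo opening may also be slow enough for hydration or rearrangement of the epoxy sulfone to compete. Fallback (sets out from 10, comes back at 28): Negishi carboalumination of 10 (AlMe3, Cp2ZrCl2) with trapping by n-BuLi and paraformaldehyde would give the (E)-allylic alcohol F1. Sharpless asymmetric epoxidation (Ti(OiPr)4, D-(−)-diethyl tartrate, t-BuOOH) would give the (2R,3R)-epoxy alcohol F2, and I2, PPh3 and imidazole would give the epoxy iodide F3. F3 would alkylate the lithiated N,N-dimethylhydrazone of 1-(tert-butyldimethylsilyloxy)propan-2-one (LiN(i-Pr)2, THF, −78 °C) to give the hydrazone F4. Aqueous oxalic acid and then TBAF would free the hydroxy keto epoxide F5. Camphorsulfonic acid would then induce 7-endo opening at the tertiary epoxide carbon with inversion to give the hydroxy oxepanone F6, which already carries C2 and C3 of the target. Horner–Wadsworth–Emmons olefination (triethyl phosphonoacetate, NaH) is not expected to be fully selective, so the (E)-unsaturated ester F7 would need purification. Reduction with i-Bu2AlH would return diol 28.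

2. Step 10. The facial selectivity of peroxide addition to the trisubstituted vinyl sulfoxide may be poor, or the oxidation at sulfur may stop short. Fallback (sets out from 14, comes back at 16): stereocontrol by selective addition is replaced by separation on the sulfur auxiliary. The epoxidation is stopped at the sulfinyl oxirane stage with one equivalent of t-BuOOLi (t-BuOOH, n-BuLi, THF, −78 °C). Compound 15 is isolated and freed by chromatography from the oxirane-epimeric sulfinyl oxirane F8, from which it differs as a diastereomer because of the fixed sulfur centre. Pure 15 is then oxidised at sulfur with n-Pr4N[RuO4] and N-methylmorpholine N-oxide to 16.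

3. Step 11. Under the forcing conditions the addition may stay incomplete, the diene product may polymerise, or the anti selectivity may erode. Fallback (sets out from 17, comes back at 19): trans hydroalumination of 17 with NaAlH2(OCH2CH2OMe)2 and iodinolysis would give (2Z)-2-iodobut-2-ene-1,4-diol F9. Suzuki–Miyaura coupling with potassium vinyltrifluoroborate (PdCl2(dppf), Cs2CO3, THF–H2O) would replace iodine by vinyl with retention to give 19.

**Further compounds**

F1 | step 15 | (2E,7R,8R)-8-(TBDPS-oxy)-3,7,11-trimethyldodeca-2,10-dien-1-ol | OC/C=C(\C)CCC[C@@H](C)[C@H](O[Si](c1ccccc1)(c1ccccc1)C(C)(C)C)CC=C(C)C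
F2 | step 15 | {(2R,3R)-3-methyl-3-[(4R,5R)-5-(TBDPS-oxy)-4,8-dimethylnon-7-en-1-yl]oxiran-2-yl}methanol | OC[C@H]1O[C@]1(C)CCC[C@@H](C)[C@H](O[Si](c1ccccc1)(c1ccccc1)C(C)(C)C)CC=C(C)C
F3 | step 15 | iodide of F2 (CH2I in place of CH2OH) | IC[C@H]1O[C@]1(C)CCC[C@@H](C)[C@H](O[Si](c1ccccc1)(c1ccccc1)C(C)(C)C)CC=C(C)C
F4 | step 15 | N,N-dimethylhydrazone of the 1-(tert-butyldimethylsilyloxy)-5-(oxiranyl)pentan-2-one obtained from F3 | CC(C)(C)[Si](C)(C)OCC(=NN(C)C)CC[C@H]1O[C@]1(C)CCC[C@@H](C)[C@H](O[Si](c1ccccc1)(c1ccccc1)C(C)(C)C)CC=C(C)C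
F5 | step 15 | 1-hydroxy-5-{(2R,3R)-3-methyl-3-[(4R,5R)-5-(TBDPS-oxy)-4,8-dimethylnon-7-en-1-yl]oxiran-2-yl}pentan-2-one | OCC(=O)CC[C@H]1O[C@]1(C)CCC[C@@H](C)[C@H](O[Si](c1ccccc1)(c1ccccc1)C(C)(C)C)CC=C(C)C
F6 | step 15 | (6R,7S)-6-hydroxy-7-methyl-7-[(4R,5R)-5-(TBDPS-oxy)-4,8-dimethylnon-7-en-1-yl]oxepan-3-one | O=C1CC[C@@H](O)[C@](C)(CCC[C@@H](C)[C@H](O[Si](c2ccccc2)(c2ccccc2)C(C)(C)C)CC=C(C)C)OC1
F7 | step 15 | ethyl (2E)-{(6R,7S)-6-hydroxy-7-methyl-7-[(4R,5R)-5-(TBDPS-oxy)-4,8-dimethylnon-7-en-1-yl]oxepan-3-ylidene}acetate | CCOC(=O)/C=C1\CC[C@@H](O)[C@](C)(CCC[C@@H](C)[C@H](O[Si](c2ccccc2)(c2ccccc2)C(C)(C)C)CC=C(C)C)OC1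
F8 | step 10 | (2R,3S)-oxirane epimer of 15 (same sulfur configuration) | Cc1ccc(cc1)[S@@](=O)[C@H]1O[C@@]1(C)CCC[C@@H](C)[C@H](O[Si](c1ccccc1)(c1ccccc1)C(C)(C)C)CC=C(C)C
F9 | step 11 | (2Z)-2-iodobut-2-ene-1,4-diol | OC/C=C(\I)CO
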